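**Assumption:** 17 has no stereocentre, and rotation about its ester axis is taken as fast, so the compound is achiral. The "single enantiomer" is therefore the compound itself, and all SMILES carry no stereodescriptors.

## The problem

- Target 17 is a depside: two hexasubstituted benzene rings joined only by an aryl ester. With no stereocentre, every difficulty is one of regiochemistry and crowding.
- Locants used throughout: ring A (phenol part) has C1 CO2Me, C2 OMe, C3 Me, C4 O-acyl, C5 Me, C6 Me. Ring B (acyl part) has C1' carboxyl, C2' OMe, C3' Me, C4' OH, C5' Cl, C6' Me. Both rings are the same 2-methoxy-3,6-dimethyl-4-oxybenzoate and differ only at C5/C5' (Me against Cl).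
- The ester bond C4–O–C(=O)–C1' is flanked by four ortho groups (C3-Me, C5-Me, C2'-OMe, C6'-Me). Acyl substitution at this carbonyl is the hindered event of any conventional route, and the acid partner would have to be freed from an equally shielded ester.
- In both rings the oxygen ortho to the carboxyl is the methyl ether and the para oxygen is free or acylated. This is the reverse of the innate order of O-alkylation of a 2,4-dihydroxybenzoate, so conventional routes pay with protecting groups.
- Fragile points: two esters open to transesterification by nucleophilic base, an aryl chloride ortho to a free phenol (lost on hydrogenolysis), and methyl ethers ortho to carbonyl groups (cleaved by boron or aluminium halides).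
- The enabling feature: in ring B the adjacent atoms C1' and C6' carry a carboxyl carbon and a methyl group, which is a but-2-ynoate. C2'–C3'–C4'–C5' carry OMe, Me, O and H, which is a 1,1-dimethoxy-2-methyl-3-silyloxybuta-1,3-diene.
- Ring B is thus the aromatised [4+2] adduct of an ynoate and a vinylketene acetal. The ester can be made while its acyl part is still a slim alkyne, and ring A (C1/C6 plus C2–C5) is the same adduct.

## Retrosynthesis

**17 ⇒ 16.** The C5'–Cl bond is cut last. In 16 the C5' hydrogen is the only arene C–H of the whole molecule, ortho to the free C4' OH and para to the C2' OMe, so electrophilic chlorination needs no directing device. Carrying the chlorine earlier would put it on the reacting terminus of the diene and slow the key step. The forward reaction must stop at monochlorination and avoid ipso or benzylic attack.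

**16 ⇒ 13 + 5 (key disconnection).** Ring B is cut at C1'–C2' and C5'–C6', a retro-[4+2] with loss of aromaticity. The neighbouring cut, the ester C(=O)–O bond, would require joining a 2,6-disubstituted acyl carbon to a 2,6-disubstituted phenol and protecting the C4' OH. The ring cut leaves the ester untouched and turns a pentasubstituted benzoate into an acyclic C4 ynoate ester 13 and the acyclic diene 5. The diene also encodes the OMe/OH differentiation: its ketene-acetal carbon becomes C2' (one OMe survives aromatisation) and its silyl enol ether becomes the free C4' OH. The forward reaction must be regioselective (diene CH2 terminus to the ynoate β-carbon) and must aromatise by loss of one methanol.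

**13 ⇒ 11 + 12.** The ester C(=O)–O bond is cut at the stage where the acyl carbon bears only an sp carbon. The crowded phenol 11 then meets the least hindered acid possible, but-2-ynoic acid 12, and a carbodiimide coupling suffices. 13 is simpler than 16 by a whole ring.

**11 ⇒ 10 ⇒ 9.** The C5–CH3 bond is cut through the aldehyde 10. In 9 the only free ring position, C5, is ortho to the phenol, so chelation-controlled ortho-formylation followed by deoxygenation of the formyl group places the methyl without regiochemical choice. Building this methyl into a second, 4-substituted diene was weighed and rejected: it would need a separate diene synthesis and a less reactive, geometry-dependent diene.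

**9 ⇒ 5 + 6.** Ring A is cut at C1–C2 and C5–C6 in the same retro-[4+2]. The partners are the same diene 5 and commercial methyl but-2-ynoate 6. This step rehearses the key step on the simplest ynoate and gives ring A with the 2-OMe/4-OH pattern already set, without protecting groups.

**5 ⇒ 4 ⇒ 2 + 3; 2 ⇒ 1.** The O–Si bond of 5 is cut to the push–pull enone 4, whose only enolisable position is the acetyl methyl. The C2–C3 bond of 4 is cut to the ketene acetal 2 and acetyl chloride 3 (C-acylation of an electron-rich alkene). 2 comes from commercial orthoester 1 by loss of methanol. One diene serves both rings, so its three-step preparation is paid once.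

## Roads not taken

**Alternative 1:** Cut the ester C(=O)–O bond of 17 with both rings finished (the obvious route).
- Phenol 11 and the acid 4-(benzyloxy)-3-chloro-6-methoxy-2,5-dimethylbenzoic acid A2 would both be made from commercial methyl 2,4-dihydroxy-3,6-dimethylbenzoate A1.
- They would be joined by mixed-anhydride or acylium activation to the benzyl ether A3 of the target, then debenzylated.
- The chosen plan is better on three counts. The bond is formed between two di-ortho-substituted partners at the most crowded point of the molecule. A1 alkylates first at the para oxygen, so each half needs protection, methylation and deprotection, plus cleavage of a shielded methyl ester to reach A2. The final debenzylation of A3 must spare an aryl chloride (hydrogenolysis) and ortho-methoxy carbonyl groups (Lewis acids).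
- The chosen plan uses no protecting group and never performs substitution at the hindered carboxyl carbon.

**Alternative 2:** Cut the ester C–O bond and the C1'–C6' bond in the biomimetic (polyketide) sense.
- Thermolysis of the diketo-dioxinone 6-(3,5-dioxohexan-2-yl)-2,2-dimethyl-4H-1,3-dioxin-4-one A4 would give an acylketene, trapped by phenol 11; aldol aromatisation would give the 2',4'-dihydroxy depside A5.
- This also forms the ester before ring B, but A5 has both ring B oxygens free. Methylating the chelated, flanked C2' OH in the presence of the C4' OH runs against innate reactivity and costs three further steps.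
- The C-methyl-branched triketide equivalent A4 needs a multistep synthesis of its own.
- Diene 5 carries the OMe/OH distinction in its oxidation pattern, which A4 cannot.

**Alternative 3:** Cut the C1'–C(=O) bond.
- Palladium-catalysed carbonylative esterification of the aryl iodide 2-chloro-4-iodo-5-methoxy-3,6-dimethylphenol A6 with phenol 11 would give the target.
- The aroyl–palladium intermediate would be 2,6-disubstituted and would have to be attacked by a hindered, ester-deactivated phenoxide. Reductive elimination is then slow against decarbonylation and reduction.
- The free phenol of A6 competes as nucleophile and would need protection.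
- The carboxyl carbon, which comes free with the ynoate in the chosen plan, has to be introduced separately, and ring A must still be made independently.

Key step: step 8

## Route

Step 1
Reactants: 1 trimethyl orthopropionate (1,1,1-trimethoxypropane)
Product: 2 1,1-dimethoxyprop-1-ene
Conditions: TMSOTf (1.1 equiv), i-Pr2NEt (1.3 equiv), CH2Cl2, −20 °C to rt; pentane, filtration, distillation
Reagents that add atoms: none
Why: Silyl-triflate ionisation of the orthoester to a dimethoxycarbenium ion and α-deprotonation by the hindered amine (the acetal-to-enol-ether elimination applied to an orthoester) should give the ketene acetal; the hindered base should not demethylate the cation.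

Step 2
Reactants: 2 1,1-dimethoxyprop-1-ene; 3 acetyl chloride
Product: 4 4,4-dimethoxy-3-methylbut-3-en-2-one
Conditions: pyridine (1.2 equiv), CH2Cl2, −20 °C to rt; distillation
Reagents that add atoms: none
Why: C-acylation of a ketene acetal by an acid chloride; the acylated dimethoxycarbenium ion loses its doubly activated α-proton to pyridine to give the push–pull enone, and pyridine rather than a trialkylamine avoids ketene formation from 3.

Step 3
Reactants: 4 4,4-dimethoxy-3-methylbut-3-en-2-one
Product: 5 1,1-dimethoxy-2-methyl-3-(trimethylsilyloxy)buta-1,3-diene
Conditions: TMSOTf (1.1 equiv), Et3N (1.5 equiv), Et2O, 0 °C; pentane, filtration, bulb-to-bulb distillation, used fresh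
Reagents that add atoms: trimethylsilyl trifluoromethanesulfonate, C[Si](C)(C)OS(=O)(=O)C(F)(F)F
Why: Soft enolisation and O-silylation of the methyl ketone, whose acetyl CH3 is the only enolisable position, is the standard way to 2-silyloxy-1,3-dienes from enones.

Step 4
Reactants: 5 1,1-dimethoxy-2-methyl-3-(trimethylsilyloxy)buta-1,3-diene (2 equiv); 6 methyl but-2-ynoate
Product: 9 methyl 4-hydroxy-2-methoxy-3,6-dimethylbenzoate, via cycloadduct 7 (not isolated), via aryl silyl ether 8 (not isolated)
Conditions: neat or PhMe, 120 °C, sealed tube; then 1 M HCl, THF, rt
Reagents that add atoms: none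
Why: Diels–Alder benzannulation of a 1,1-dialkoxy-3-silyloxydiene with an acetylenic ester; the CH2 terminus of 5 bonds to the β-carbon of 6 and the acetal carbon to the α-carbon, adduct 7 aromatises by loss of methanol to 8, and acid cleaves the silyl ether, so the ketene-acetal oxygen ends as 2-OMe and the enol-silane oxygen as the free 4-OH.

Step 5
Reactants: 9 methyl 4-hydroxy-2-methoxy-3,6-dimethylbenzoate
Product: 10 methyl 3-formyl-4-hydroxy-6-methoxy-2,5-dimethylbenzoate
Conditions: MgCl2 (2 equiv), Et3N (4 equiv), (CH2O)n (6 equiv), MeCN, reflux; 1 M HCl work-up
Reagents that add atoms: paraformaldehyde (as formaldehyde), C=O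
Why: Casnati–Skattebøl ortho-formylation; the magnesium phenoxide delivers formaldehyde through a six-membered chelate to the only free ortho carbon (C5), and a second formaldehyde oxidises the benzylic alkoxide by hydride transfer; 4-hydroxybenzoate esters are established substrates.

Step 6
Reactants: 10 methyl 3-formyl-4-hydroxy-6-methoxy-2,5-dimethylbenzoate
Product: 11 methyl 4-hydroxy-2-methoxy-3,5,6-trimethylbenzoate
Conditions: Et3SiH (3 equiv), TFA, CH2Cl2, 0 °C to rt
Reagents that add atoms: none
Why: Ionic hydrogenation; after the first hydride transfer the benzylic oxygen ionises to a cation stabilised by the ortho OH and para OMe (ortho-quinone-methide type), which takes a second hydride; esters and aryl ethers are inert.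

Step 7
Reactants: 11 methyl 4-hydroxy-2-methoxy-3,5,6-trimethylbenzoate; 12 but-2-ynoic acid
Product: 13 methyl 4-(but-2-ynoyloxy)-2-methoxy-3,5,6-trimethylbenzoate
Conditions: DCC (1.3 equiv), DMAP (0.1 equiv), CH2Cl2, 0 °C to rt
Reagents that add atoms: none
Why: Steglich esterification; the carbonyl of 12 is flanked only by an sp carbon, so even the 2,6-dimethylphenol 11 should be acylated, and catalytic DMAP at 0 °C limits conjugate addition to the ynoate; aryl alk-2-ynoates are routinely made this way.

Step 8
Reactants: 13 methyl 4-(but-2-ynoyloxy)-2-methoxy-3,5,6-trimethylbenzoate; 5 1,1-dimethoxy-2-methyl-3-(trimethylsilyloxy)buta-1,3-diene (2.5 equiv)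
Product: 16 3-methoxy-4-(methoxycarbonyl)-2,5,6-trimethylphenyl 4-hydroxy-2-methoxy-3,6-dimethylbenzoate, via cycloadduct 14 (not isolated), via aryl silyl ether 15 (not isolated)
Conditions: PhMe, 110–120 °C, sealed tube; then 1 M HCl, THF, rt
Reagents that add atoms: none
Why: Mechanism: thermal [4+2] cycloaddition of the electron-rich diene 5 to the aryl ynoate 13 (concerted and asynchronous, or Mukaiyama–Michael addition followed by ring closure; both give 14), then aromatisation. The closest known reaction type is the Diels–Alder benzannulation of 1,1-dialkoxy-3-silyloxybutadienes with acetylenic esters, which gives 4-hydroxy-2-alkoxybenzoates. Ring B is closed as a six-membered carbocycle by two intermolecular C–C bonds, C5'–C6' (diene CH2 to ynoate β-carbon) and C2'–C1' (acetal carbon to ynoate α-carbon). No stereocentre is formed: 14 has none and becomes planar on aromatisation. The selectivity needed is regioselectivity, secured by matched polarisation: the 3-silyloxy and 1,1-dimethoxy donors both raise the HOMO coefficient at the unsubstituted CH2 terminus, the ester places the largest LUMO coefficient on the methyl-bearing β-carbon, and the CH2 is the only unhindered nucleophilic terminus. Aromatisation is unambiguous because the only path from 14 to an arene is loss of one methanol across C2'/C5', which leaves exactly one methyl ether ortho to the carboxyl, while the silyl enol ether becomes the free para OH on acidic work-up. The aryl ester lowers the ynoate LUMO relative to the methyl ester 6 of step 4, and the four ortho groups that would block an acyl substitution lie far from the reacting alkyne.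

Step 9
Reactants: 16 3-methoxy-4-(methoxycarbonyl)-2,5,6-trimethylphenyl 4-hydroxy-2-methoxy-3,6-dimethylbenzoate
Product: 17 3-methoxy-4-(methoxycarbonyl)-2,5,6-trimethylphenyl 3-chloro-4-hydroxy-6-methoxy-2,5-dimethylbenzoate
Conditions: SO2Cl2 (1.05 equiv), CH2Cl2–Et2O, 0 °C, dark
Reagents that add atoms: sulfuryl chloride, O=S(=O)(Cl)Cl
Why: Electrophilic aromatic chlorination at the only C–H of either ring (C5'), ortho to the free OH and para to the OMe of ring B; one equivalent at 0 °C in the dark should avoid ipso attack and radical benzylic chlorination, and ring A is fully substituted and deactivated by O-acylation.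

## Compound list

1 | trimethyl orthopropionate (1,1,1-trimethoxypropane) | CCC(OC)(OC)OC | starting material
2 | 1,1-dimethoxyprop-1-ene | CC=C(OC)OC | intermediate
3 | acetyl chloride | CC(=O)Cl | starting material
4 | 4,4-dimethoxy-3-methylbut-3-en-2-one | CC(=O)C(C)=C(OC)OC | intermediate
5 | 1,1-dimethoxy-2-methyl-3-(trimethylsilyloxy)buta-1,3-diene | COC(OC)=C(C)C(=C)O[Si](C)(C)C | intermediate
6 | methyl but-2-ynoate | CC#CC(=O)OC | starting material
7 | methyl 6,6-dimethoxy-2,5-dimethyl-4-(trimethylsilyloxy)cyclohexa-1,4-diene-1-carboxylate (cycloadduct, not isolated) | COC(=O)C1=C(C)CC(O[Si](C)(C)C)=C(C)C1(OC)OC | intermediate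
8 | methyl 2-methoxy-3,6-dimethyl-4-(trimethylsilyloxy)benzoate (not isolated) | COC(=O)c1c(C)cc(O[Si](C)(C)C)c(C)c1OC | intermediate
9 | methyl 4-hydroxy-2-methoxy-3,6-dimethylbenzoate | COC(=O)c1c(C)cc(O)c(C)c1OC | intermediate
10 | methyl 3-formyl-4-hydroxy-6-methoxy-2,5-dimethylbenzoate | COC(=O)c1c(C)c(C=O)c(O)c(C)c1OC | intermediate
11 | methyl 4-hydroxy-2-methoxy-3,5,6-trimethylbenzoate | COC(=O)c1c(C)c(C)c(O)c(C)c1OC | intermediate
12 | but-2-ynoic acid | CC#CC(=O)O | starting material
13 | methyl 4-(but-2-ynoyloxy)-2-methoxy-3,5,6-trimethylbenzoate | COC(=O)c1c(C)c(C)c(OC(=O)C#CC)c(C)c1OC | intermediate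
14 | 3-methoxy-4-(methoxycarbonyl)-2,5,6-trimethylphenyl 6,6-dimethoxy-2,5-dimethyl-4-(trimethylsilyloxy)cyclohexa-1,4-diene-1-carboxylate (cycloadduct, not isolated) | COC(=O)c1c(C)c(C)c(OC(=O)C2=C(C)CC(O[Si](C)(C)C)=C(C)C2(OC)OC)c(C)c1OC | intermediate
15 | 3-methoxy-4-(methoxycarbonyl)-2,5,6-trimethylphenyl 2-methoxy-3,6-dimethyl-4-(trimethylsilyloxy)benzoate (not isolated) | COC(=O)c1c(C)c(C)c(OC(=O)c2c(C)cc(O[Si](C)(C)C)c(C)c2OC)c(C)c1OC | intermediate
16 | 3-methoxy-4-(methoxycarbonyl)-2,5,6-trimethylphenyl 4-hydroxy-2-methoxy-3,6-dimethylbenzoate | COC(=O)c1c(C)c(C)c(OC(=O)c2c(C)cc(O)c(C)c2OC)c(C)c1OC | intermediate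
17 | 3-methoxy-4-(methoxycarbonyl)-2,5,6-trimethylphenyl 3-chloro-4-hydroxy-6-methoxy-2,5-dimethylbenzoate (CNP0192286.0) | COC(=O)c1c(C)c(C)c(OC(=O)c2c(C)c(Cl)c(O)c(C)c2OC)c(C)c1OC | target

## Step count and risks

Total step count: 9. Longest linear sequence: 9 steps (1 → 2 → 4 → 5 → 9 → 10 → 11 → 13 → 16 → 17). Diene 5 is made once and enters at steps 4 and 8.

**Step 8 (key step).**
- What may go wrong: cycloaddition to a β-methyl-substituted ynoate may be slower than thermal or adventitious protic decomposition of the diene. The 1,1-disubstituted diene terminus disfavours the s-cis conformer. A stepwise pathway may stop after conjugate addition without ring closure.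
- Fallback: form the ester bond by classical acyl substitution, setting out from 9 (with 11) and returning at 16.
- Benzylation of 9 (BnBr, K2CO3, acetone) should give methyl 4-(benzyloxy)-2-methoxy-3,6-dimethylbenzoate F1.
- Forcing saponification (KOH, DMSO–H2O, 100 °C) should give 4-(benzyloxy)-2-methoxy-3,6-dimethylbenzoic acid F2.
- Activation with trifluoroacetic anhydride (PhMe, rt) in the presence of 11 should give, through the acylium-type mixed anhydride, 3-methoxy-4-(methoxycarbonyl)-2,5,6-trimethylphenyl 4-(benzyloxy)-2-methoxy-3,6-dimethylbenzoate F3.
- Hydrogenolysis (H2, Pd/C, EtOAc) of F3 comes back to 16 before chlorination.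

**Step 4.**
- What may go wrong: the same cycloaddition with the less electrophilic methyl ester; slow reaction with loss of diene is the likely failure.
- Fallback: change the dienophile class, setting out from 5 and returning at 9.
- Commercial methyl buta-2,3-dienoate F4 offers a strained, ester-conjugated C=C that should react with 5 at rt to 60 °C. This gives methyl 2,2-dimethoxy-3-methyl-6-methylidene-4-(trimethylsilyloxy)cyclohex-3-ene-1-carboxylate F5, a known mode of reaction of allenic esters with silyloxydienes.
- Acid treatment (1 M HCl, THF) of F5 should cause β-elimination of methanol, prototropic shift of the exocyclic alkene into the ring and desilylation, giving 9.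
- This changes the bond-forming partner and the aromatisation path, not only the conditions.

**Step 2.**
- What may go wrong: demethylation of the acylated dimethoxycarbenium ion by chloride (collapse to the β-keto ester level) may outrun deprotonation. Ketene formation from 3 with [2+2] addition to the ketene acetal is a second failure path.
- Fallback: build the C–C bond by alkene acylation at the dichloride level, setting out from 3 and returning at 4.
- AlCl3-mediated acylation of 1,1-dichloroprop-1-ene with 3 (CH2Cl2, 0 °C) and loss of HCl should give 4,4-dichloro-3-methylbut-3-en-2-one F6.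
- Double addition–elimination with NaOMe (2 equiv, MeOH, 0 °C) should give 4.

**Step 1.**
- What may go wrong: demethylation of the dimethoxycarbenium ion instead of α-deprotonation, and loss of the volatile, hydrolytically labile ketene acetal on isolation.
- Fallback: reductive elimination instead of acid-mediated elimination, setting out from 1 and returning at 2.
- α-Bromination of 1 (Br2, pyridine) should give 2-bromo-1,1,1-trimethoxypropane F7.
- Sodium metal (2 equiv, Et2O, reflux) should remove bromide and methoxide to give 2.

**Step 5.**
- What may go wrong: slow formylation of a phenoxide that is deactivated by the para ester and flanked by a methyl group, with competing O-methoxymethylation or diarylmethane formation.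
- Fallback: install the methyl by cross-coupling, setting out from 9 and returning at 11 (10 is bypassed).
- Bromination of 9 (NBS, MeCN, 0 °C) at the only free position should give methyl 3-bromo-4-hydroxy-6-methoxy-2,5-dimethylbenzoate F8.
- Suzuki–Miyaura methylation (trimethylboroxine, Pd(OAc)2/SPhos, K2CO3, dioxane–H2O, 90 °C) should give 11.

## Further compounds

F1 | step 8 | methyl 4-(benzyloxy)-2-methoxy-3,6-dimethylbenzoate | COC(=O)c1c(C)cc(OCc2ccccc2)c(C)c1OC
F2 | step 8 | 4-(benzyloxy)-2-methoxy-3,6-dimethylbenzoic acid | OC(=O)c1c(C)cc(OCc2ccccc2)c(C)c1OC
F3 | step 8 | 3-methoxy-4-(methoxycarbonyl)-2,5,6-trimethylphenyl 4-(benzyloxy)-2-methoxy-3,6-dimethylbenzoate | COC(=O)c1c(C)c(C)c(OC(=O)c2c(C)cc(OCc3ccccc3)c(C)c2OC)c(C)c1OC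
F4 | step 4 | methyl buta-2,3-dienoate | COC(=O)C=C=C
F5 | step 4 | methyl 2,2-dimethoxy-3-methyl-6-methylidene-4-(trimethylsilyloxy)cyclohex-3-ene-1-carboxylate (racemic, not isolated) | COC(=O)C1C(=C)CC(O[Si](C)(C)C)=C(C)C1(OC)OC
F6 | step 2 | 4,4-dichloro-3-methylbut-3-en-2-one | CC(=O)C(C)=C(Cl)Cl
F7 | step 1 | 2-bromo-1,1,1-trimethoxypropane (racemic) | CC(Br)C(OC)(OC)OC
F8 | step 5 | methyl 3-bromo-4-hydroxy-6-methoxy-2,5-dimethylbenzoate | COC(=O)c1c(C)c(Br)c(O)c(C)c1OC
A1 | alternative 1 | methyl 2,4-dihydroxy-3,6-dimethylbenzoate | COC(=O)c1c(C)cc(O)c(C)c1O
A2 | alternative 1 | 4-(benzyloxy)-3-chloro-6-methoxy-2,5-dimethylbenzoic acid | OC(=O)c1c(C)c(Cl)c(OCc2ccccc2)c(C)c1OC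
A3 | alternative 1 | 3-methoxy-4-(methoxycarbonyl)-2,5,6-trimethylphenyl 4-(benzyloxy)-3-chloro-6-methoxy-2,5-dimethylbenzoate | COC(=O)c1c(C)c(C)c(OC(=O)c2c(C)c(Cl)c(OCc3ccccc3)c(C)c2OC)c(C)c1OC
A4 | alternative 2 | 6-(3,5-dioxohexan-2-yl)-2,2-dimethyl-4H-1,3-dioxin-4-one (racemic, configurationally labile) | CC(=O)CC(=O)C(C)C1=CC(=O)OC(C)(C)O1
A5 | alternative 2 | 3-methoxy-4-(methoxycarbonyl)-2,5,6-trimethylphenyl 2,4-dihydroxy-3,6-dimethylbenzoate | COC(=O)c1c(C)c(C)c(OC(=O)c2c(C)cc(O)c(C)c2O)c(C)c1OC
A6 | alternative 3 | 2-chloro-4-iodo-5-methoxy-3,6-dimethylphenol | Cc1c(O)c(Cl)c(C)c(I)c1OC
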